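**Two constants.** The midnight run offers two constants before any mechanism is chosen. Its first reading, 21.0% of the charge at 1.8 min, gives a pseudo-first-order making constant of 0.131 min⁻¹, so X is born on average at 7.63 min. Its last reading, 79.5% of the charge at 32 min, has therefore aged 24.4 min, and that gives 0.00940 min⁻¹ for the leak, the share of the standing X lost per minute. Making and leak cross at 21.7 min, and the highest midnight reading stands at 24 min.

| flask | E | G | time |
|---|---|---|---|
| dusk | 0.300 M | 0.900 M |  |
| dawn | 0.600 M | 0.900 M |  |
| midnight | 0.300 M | 1.40 M |  |
| noon | 0.300 M | 2.20 M | 32 min |

| run | time / min | [X] / M |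
|---|---|---|
| dusk run | 1.8 | 0.0406 |
| dusk run | 5.5 | 0.1020 |
| dusk run | 11 | 0.1563 |
| dusk run | 17 | 0.1893 |
| dusk run | 24 | 0.2116 |
| dusk run | 32 | 0.2212 |
| dawn run | 1.8 | 0.0804 |
| dawn run | 5.5 | 0.1895 |
| dawn run | 11 | 0.2883 |
| dawn run | 17 | 0.3442 |
| dawn run | 24 | 0.3828 |
| dawn run | 32 | 0.4038 |
| midnight run | 1.8 | 0.0630 |
| midnight run | 5.5 | 0.1443 |
| midnight run | 11 | 0.2036 |
| midnight run | 17 | 0.2302 |
| midnight run | 24 | 0.2408 |
| midnight run | 32 | 0.2386 |

(readings scatter by 9 × 10⁻⁴ M)

- Overall: E + G -> X.
- Constant volume, constant temperature.
- A reading of a species includes what of it is bound.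
- An order is taken over about fifteen percent of the charge, up and down.

- order of the initial rate in [G], near the charge of the dusk run, the rate being that where two percent of its E are X
- order of the initial rate in [E], near the charge of the dusk run, the rate being that where two percent of its E are X (one fixed amount of X, the same in the runs compared)
- X in the noon run at 32 min, as a share of the E charged

**The question reversed.** For noon to end close to its whole charge, leak times age would have to be small beside one, and the crossing itself may lie before 32 min without harm to that. The first readings of midnight and dusk stand at a ratio of 1.55 for a ratio of 1.56 in G, so I scale making with G and get 0.206 min⁻¹ for noon. The noon crossing then falls at 15.7 min, earlier than the time asked, so X stands past its peak at that time, but the test is the product: the age is 27.1 min, leak times age is 0.255, which is not small beside one, and I expect 77.5% of the charge as X.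

**The forecast.** It gives 1 for the order in G, 1.02 for the order in E and 79.5% for noon, reasoning “so X is being lost”. My noon share is lower than its share.

**The result.** The flask gives 1.1 in G, 1.0 in E and 76.5% at noon, and the forecast stands within its margins.

    2 G ⇌ G2, settled at all times (33.10 L mol⁻¹)
    E + G2 → X + G (0.2130 L mol⁻¹ min⁻¹)
    X + G → L (0.06600 L mol⁻¹ min⁻¹)
    2 G → Jy (0.3078 L mol⁻¹ min⁻¹)

**The leak.** The leak is the path from X and G to L: the noon run gives 76.5% with it and 99.5% without it, and a flask behaving that way would have proved the forecast wrong. My leak over the noon age removes 22.5% of the charge. On the dusk run, whose making constant of 0.0808 min⁻¹ is smaller than that of the midnight run, the full two-step curve with that constant and the midnight leak gives 75.2% at 32 min, where the reading stands at 73.7%.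

(The readings were computed with constants of no real substance, noise included.)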